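The numbers in the tables stem from a simulated flask for substances that don't exist, and the scatter is random.

I kept books on the carrier.

| setting | larch | elm | maple | flask |
|---|---|---|---|---|
| substrate | 20 mM | 20 mM | 40 mM | 20 mM |
| salt in the second phase | 1 equiv | 1 equiv | 1 equiv | 1.00 equiv |
| spent carrier | 0.5 mol% | 0.75 mol% | 1 mol% | 1 mol% |
| impurity | 32 µM | 32 µM | 32 µM | 32 µM |
| remark | run made earlier | run made earlier | run made earlier |  |
| volume of the second phase over the first |  |  |  | 0.50 |

| run | time / min | product / % |
|---|---|---|
| larch | 8.00 | 48.3 |
| larch | 15.0 | 66.1 |
| larch | 40.0 | 87.9 |
| larch | 90.0 | 94.6 |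
| elm | 8.00 | 65.4 |
| elm | 15.0 | 80.0 |
| elm | 40.0 | 95.1 |
| elm | 90.0 | 97.9 |
| maple | 8.00 | 87.5 |
| maple | 15.0 | 92.9 |
| maple | 40.0 | 98.0 |
| maple | 90.0 | 97.4 |

(each reading ± 1 percentage point)

- apparent order in spent carrier when 5.0 % of the substrate are converted (percent change of the rate of making product for one percent more spent carrier charged)

The flask charged C = 200 µM of spent carrier beside 32 µM of impurity, and because impurity was the limiting reagent of the step that turns fresh carrier into spent catalyst, my ledger held one debit, at most one carrier per impurity:

carrier still working, at the least, W = C − impurity = 168 µM

I assumed that at a fixed conversion substrate, salt and spent salt stood at the same levels for a small change of carrier charge, and since impurity and substrate competed for the same fresh carrier, I took the loss L by that conversion as independent of C, with the rate following C − L: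

order = C / (C − L), and with L at its full debit, C / W = 1.19

I called this last figure the ledger ceiling, charge over charge less impurity.

Larch and elm pointed to the debit. Their charges stood at a ratio of 100 µM to 150 µM, or 1.50, and their charges less the full impurity at 1.74, while product over the unreacted rest of the substrate after 8.00 min gave a ratio, as a reading with its scatter, of 2.02, above the charge ratio; larch's own ceiling was 1.47.

How much of the debit had fallen due by 5.0 % conversion I could not read, so I committed only to an order between 1 and 1.19. The forecast gave 1.13, from 1.03 to 1.21, observing of the apparent constants that “These rise faster than the carrier charge”; its range was narrower than my bracket.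

The flask gave 1.1, inside that range and below the ceiling.

    spent carrier + salt in the second phase ⇌ fresh carrier + spent salt in the second phase (K = 0.350, k = 13.0 /M/s)
    substrate + fresh carrier → product + spent carrier (k = 190 /M/s)
    fresh carrier + impurity → spent catalyst (k = 3700 /M/s)

At the start of the flask, fresh carrier met substrate at 3.80 /s and impurity at 0.118 /s, although per unit of concentration impurity was quicker by a selectivity factor S of 19.5. At 5.0 % conversion that factor reckons 36.8 % of the impurity as left in the flask, a loss L of 20.2 µM against the full 32 µM, which makes C / (C − L) equal to 1.11, and by 0.250 h spent catalyst stood at 16.0 % of the catalyst charged.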